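## Retrosynthetic overview

1. Elemane numbering is used in both halves: C10 quaternary, C5 CH–isopropenyl, C6/C9 ring CH2, C7/C8 ring fusion, C11/C12 lactone α-C/C=O, C13 linker CH2. Primed atoms belong to the half with the saturated lactone.
2. Butenolide (last ring): ketol 23 is acylated at O8 by phosphono acid 30, then an intramolecular Horner–Wadsworth–Emmons reaction closes C7=C11. The linker bond C13–C13' and the C11'–H centre come from a decarboxylative Giese addition to α-methylene lactone 17.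
3. Saturated γ-lactone: equatorial hydride attack on the C8' ketone of 12, then O8'–C12' closure. The ketone comes from the C7'=C8' alkene of 9 by epoxidation and Meinwald rearrangement.
4. Carbocycle C5'–C10' (first ring): catalytic enantioselective Diels–Alder reaction of diene 7 with keto enal 3, forming C5'–C6' and C9'–C10'. The carbocycle C5–C10 of the other half comes from the same reaction with silyloxydiene 19 and the mirror-image catalyst.
5. Enabling feature: in ring C5'–C10' the quaternary C10' (CH3, vinyl = methylenated CHO) sits next to C5'–H (isopropenyl = methylenated acetyl, cis to CH3). C6' and C9' are bare CH2 groups, C7' (para to C10') carries the only carbon branch, and C7'–C8' (H, O) is an oxidised alkene, so the ring is a complete [4+2] retron. Ring order: carbocycle, γ-lactone, second carbocycle, butenolide.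

Key step: step 4

Assumption: the (S)-configured oxazaborolidinium ion is taken to give the (4R,5R) adduct 8 and its enantiomer the (1S,6S) adduct 20. If the sense of induction is the reverse, the two catalyst enantiomers of steps 4 and 11 change places.

## Route

Step 1
Reactants: 1 methylglyoxal (2-oxopropanal, aqueous solution); 2 2-(triphenyl-λ5-phosphanylidene)propanal
Product: 3 (E)-2-methyl-4-oxopent-2-enal
Conditions: CH2Cl2/H2O, 0 °C → rt, 1 in slight excess
Reagents that add atoms: none
Why: Wittig olefination in which the stabilised formyl ylide reacts only with the far more electrophilic aldehyde carbonyl of the α-keto aldehyde and, as stabilised ylides do, should give the E-alkene with acetyl and formyl trans.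

Step 2
Reactants: 4 isoprene (2-methylbuta-1,3-diene)
Product: 6 3-methylidenepent-4-enoic acid, via allylpotassium species 5 (not isolated)
Conditions: LiN(i-Pr)2, KOt-Bu, THF, −78 °C; CO2 (solid); 1 M HCl
Reagents that add atoms: carbon dioxide O=C=O
Why: Allylic metalation–carboxylation in which the amide/alkoxide superbase removes a methyl proton of isoprene without adding to the diene, and the symmetric 2-vinylallyl anion gives the same 2-substituted diene from either CH2 terminus.

Step 3
Reactants: 6 3-methylidenepent-4-enoic acid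
Product: 7 methyl 3-methylidenepent-4-enoate
Conditions: MeI, KHCO3, DMF, rt
Reagents that add atoms: iodomethane CI
Why: Carboxylate O-alkylation (SN2) under a base too weak to move the double bonds into conjugation with the ester.

Step 4
Reactants: 7 methyl 3-methylidenepent-4-enoate; 3 (E)-2-methyl-4-oxopent-2-enal
Product: 8 methyl 2-[(4R,5R)-5-acetyl-4-formyl-4-methylcyclohex-1-en-1-yl]acetate
Conditions: (S)-1-(2-methylphenyl)-3,3-diphenyltetrahydro-1H,3H-pyrrolo[1,2-c][1,3,2]oxazaborole (20 mol %), Tf2NH (18 mol %), CH2Cl2, −78 → −40 °C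
Reagents that add atoms: none
Why: The oxazaborolidinium ion binds the formyl oxygen of 3 and lowers the LUMO of the C5'=C10' alkene, which undergoes a concerted but asynchronous suprafacial [4+2] cycloaddition (Diels–Alder reaction) with s-cis 7, the C5'–C6' bond running ahead of C9'–C10'. The closest known reaction type is the oxazaborolidinium-catalysed enantioselective Diels–Alder reaction of α-methyl-β-substituted enals with 2-alkylbuta-1,3-dienes. The one ring closed is the six-membered carbocycle C5'–C10', closed in the [4+2] mode by the two σ bonds C5'–C6' and C9'–C10', which leaves the C7'=C8' alkene as a handle. The relative configuration of C5' and the quaternary C10' (acetyl cis to methyl, trans to formyl) is carried over stereospecifically from the E geometry of 3, and the absolute configuration of both is set by the catalyst, whose aryl groups shield one face of the bound enal. The step needs orientation and site selectivity: the more nucleophilic terminus C6' (next to the substituted C7') attacks the unhindered, formyl-β carbon C5', which puts C7' para to C10', and masking the isopropenyl group as acetyl leaves 3 with a single C=C bond. No endo/exo question arises because both diene termini are CH2 groups.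

Step 5
Reactants: 8 methyl 2-[(4R,5R)-5-acetyl-4-formyl-4-methylcyclohex-1-en-1-yl]acetate
Product: 9 methyl 2-[(4S,5S)-4-ethenyl-4-methyl-5-(prop-1-en-2-yl)cyclohex-1-en-1-yl]acetate
Conditions: Zn, CH2Br2, TiCl4 (pre-aged in THF, 5 °C); then 8, CH2Cl2, 0 °C → rt
Reagents that add atoms: dibromomethane BrCBr
Why: Takai–Lombardo methylenation, whose non-basic zinc/titanium methylene reagent turns formyl into vinyl and acetyl into isopropenyl, leaves the ester alone and enolises neither the ketone nor the 1,4-keto aldehyde, so C5' keeps its configuration.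

Step 6
Reactants: 9 methyl 2-[(4S,5S)-4-ethenyl-4-methyl-5-(prop-1-en-2-yl)cyclohex-1-en-1-yl]acetate
Product: 10 methyl 2-[(1S,3S,4S,6S)-4-ethenyl-4-methyl-3-(prop-1-en-2-yl)-7-oxabicyclo[4.1.0]heptan-1-yl]acetate (epoxide oxygen trans to the C10' methyl group)
Conditions: mCPBA (1 equiv), CH2Cl2, −20 °C
Reagents that add atoms: 3-chloroperbenzoic acid O=C(OO)c1cccc(Cl)c1
Why: Prilezhaev epoxidation in which the trisubstituted ring alkene is the most electron-rich of the three (the selectivity known from limonene) and the peracid should approach opposite the axial C10' methyl group, although either epoxide would serve in step 7.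

Step 7
Reactants: 10 methyl 2-[(1S,3S,4S,6S)-4-ethenyl-4-methyl-3-(prop-1-en-2-yl)-7-oxabicyclo[4.1.0]heptan-1-yl]acetate
Product: 12 methyl 2-[(1R,4S,5S)-4-ethenyl-4-methyl-2-oxo-5-(prop-1-en-2-yl)cyclohexyl]acetate, via axial keto ester 11 (not isolated)
Conditions: Bi(OTf)3 (2 mol %), CH2Cl2, 0 °C; then K2CO3 (cat.), MeOH, rt
Reagents that add atoms: none
Why: Meinwald rearrangement in which the Lewis acid opens the tertiary C7'–O bond and a 1,2-hydride shift from C8' gives the C8' ketone (as limonene oxide gives dihydrocarvone), after which carbonate-mediated enolisation moves the C7' side chain into the equatorial position, cis to the isopropenyl group.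

Step 8
Reactants: 12 methyl 2-[(1R,4S,5S)-4-ethenyl-4-methyl-2-oxo-5-(prop-1-en-2-yl)cyclohexyl]acetate
Product: 14 (3aR,5S,6S,7aR)-6-ethenyl-6-methyl-5-(prop-1-en-2-yl)hexahydro-1-benzofuran-2(3H)-one, via hydroxy ester 13 (not isolated)
Conditions: LiBH(s-Bu)3, THF, −78 → 0 °C; AcOH
Reagents that add atoms: none
Why: Diastereoselective ketone reduction followed by lactonisation, in which the bulky borohydride attacks along the equatorial trajectory because the axial C10' methyl group blocks the other face, so the C8' alkoxide is axial, cis to the C7' side chain, and closes the cis-fused γ-lactone by expelling methoxide.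

Step 9
Reactants: 14 (3aR,5S,6S,7aR)-6-ethenyl-6-methyl-5-(prop-1-en-2-yl)hexahydro-1-benzofuran-2(3H)-one
Product: 17 (3aR,5S,6S,7aR)-6-ethenyl-6-methyl-3-methylidene-5-(prop-1-en-2-yl)hexahydro-1-benzofuran-2(3H)-one, via Mannich base 15 (not isolated), via methiodide 16 (not isolated)
Conditions: LiN(i-Pr)2, THF, −78 °C; CH2=NMe2+ I−, −78 °C → rt; MeI, MeOH, rt; aq. NaHCO3, CH2Cl2, rt
Reagents that add atoms: dimethyl(methylidene)ammonium iodide C=[N+](C)C.[I-]
Why: Mannich aminomethylation of the lactone enolate followed by quaternisation and Hofmann-type elimination is the standard α-methylenation of γ-lactones, and the transient C11' centre is erased again.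

Step 10
Reactants: 18 methyl vinyl ketone (but-3-en-2-one)
Product: 19 (buta-1,3-dien-2-yloxy)tri(propan-2-yl)silane
Conditions: i-Pr3SiOTf, Et3N, Et2O, 0 °C
Reagents that add atoms: triisopropylsilyl trifluoromethanesulfonate CC(C)[Si](OS(=O)(=O)C(F)(F)F)(C(C)C)C(C)C
Why: Soft enolisation and O-silylation of the enone give the robust 2-silyloxydiene.

Step 11
Reactants: 19 (buta-1,3-dien-2-yloxy)tri(propan-2-yl)silane; 3 (E)-2-methyl-4-oxopent-2-enal
Product: 20 (1S,6S)-6-acetyl-1-methyl-4-[(triisopropylsilyl)oxy]cyclohex-3-ene-1-carbaldehyde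
Conditions: (R)-1-(2-methylphenyl)-3,3-diphenyltetrahydro-1H,3H-pyrrolo[1,2-c][1,3,2]oxazaborole (20 mol %), Tf2NH (18 mol %), CH2Cl2, −78 °C
Reagents that add atoms: none
Why: Enantioselective Diels–Alder reaction of the type used in step 4, in which the silyloxy group makes C6 the strongly nucleophilic terminus (C7–O para to C10), the E geometry of 3 again sets acetyl cis to methyl, and the mirror-image catalyst sets the opposite absolute configuration at C5 and C10.

Step 12
Reactants: 20 (1S,6S)-6-acetyl-1-methyl-4-[(triisopropylsilyl)oxy]cyclohex-3-ene-1-carbaldehyde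
Product: 21 {[(4R,5R)-4-ethenyl-4-methyl-5-(prop-1-en-2-yl)cyclohex-1-en-1-yl]oxy}tri(propan-2-yl)silane
Conditions: Zn, CH2Br2, TiCl4 (pre-aged in THF, 5 °C); then 20, CH2Cl2, 0 °C → rt
Reagents that add atoms: dibromomethane BrCBr
Why: Takai–Lombardo methylenation as in step 5, non-basic so that C5 is not epimerised, with the bulky silyl enol ether expected to survive the THF-tempered titanium reagent.

Step 13
Reactants: 21 {[(4R,5R)-4-ethenyl-4-methyl-5-(prop-1-en-2-yl)cyclohex-1-en-1-yl]oxy}tri(propan-2-yl)silane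
Product: 23 (2R,4R,5R)-4-ethenyl-2-hydroxy-4-methyl-5-(prop-1-en-2-yl)cyclohexan-1-one, via silyloxy ketone 22 (not isolated)
Conditions: mCPBA (1 equiv), CH2Cl2, −40 → 0 °C; then Et3N·3HF, THF, rt
Reagents that add atoms: 3-chloroperbenzoic acid O=C(OO)c1cccc(Cl)c1
Why: Rubottom oxidation in which the silyl enol ether is by far the most electron-rich alkene, the oxidant comes from the face opposite the axial C10 methyl group, and the resulting equatorial C8–O bond (trans to that methyl group) is also the thermodynamically preferred one.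

Step 14
Reactants: 24 allyl 2-(diethoxyphosphoryl)acetate; 25 tert-butyl bromoacetate
Product: 26 4-tert-butyl 1-(prop-2-en-1-yl) 2-(diethoxyphosphoryl)butanedioate (racemic)
Conditions: NaH, THF, 0 °C → rt
Reagents that add atoms: none
Why: SN2 alkylation of the stabilised phosphonoacetate carbanion with a highly reactive α-bromo ester.

Step 15
Reactants: 26 4-tert-butyl 1-(prop-2-en-1-yl) 2-(diethoxyphosphoryl)butanedioate
Product: 27 3-(diethoxyphosphoryl)-4-oxo-4-(prop-2-en-1-yloxy)butanoic acid (racemic)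
Conditions: CF3CO2H, CH2Cl2, 0 °C → rt
Reagents that add atoms: none
Why: Acidolysis (E1) cleaves only the tert-butyl ester and leaves the allyl ester and the phosphonate untouched.

Step 16
Reactants: 27 3-(diethoxyphosphoryl)-4-oxo-4-(prop-2-en-1-yloxy)butanoic acid; 17 (3aR,5S,6S,7aR)-6-ethenyl-6-methyl-3-methylidene-5-(prop-1-en-2-yl)hexahydro-1-benzofuran-2(3H)-one
Product: 29 prop-2-en-1-yl 2-(diethoxyphosphoryl)-4-[(3S,3aR,5S,6S,7aR)-6-ethenyl-6-methyl-2-oxo-5-(prop-1-en-2-yl)octahydro-1-benzofuran-3-yl]butanoate (both epimers at the phosphonate carbon), via N-acyloxyphthalimide 28 (not isolated)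
Conditions: N-hydroxyphthalimide, DIC, DMAP (cat.), CH2Cl2, rt; then 17, Ru(bpy)3(PF6)2 (1 mol %), diethyl 2,6-dimethyl-1,4-dihydropyridine-3,5-dicarboxylate, i-Pr2NEt, CH2Cl2, blue LED, rt
Reagents that add atoms: none
Why: Decarboxylative Giese addition in which single-electron reduction of the N-acyloxyphthalimide releases CO2 and a nucleophilic primary radical that adds only to the electron-poor methylene C13' of 17, and the C11' radical then takes hydrogen from the dihydropyridine on the convex face of the cis-fused bicycle (the face of H7' and H8'), which places the new chain on the concave face as required.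

Step 17
Reactants: 29 prop-2-en-1-yl 2-(diethoxyphosphoryl)-4-[(3S,3aR,5S,6S,7aR)-6-ethenyl-6-methyl-2-oxo-5-(prop-1-en-2-yl)octahydro-1-benzofuran-3-yl]butanoate
Product: 30 2-(diethoxyphosphoryl)-4-[(3S,3aR,5S,6S,7aR)-6-ethenyl-6-methyl-2-oxo-5-(prop-1-en-2-yl)octahydro-1-benzofuran-3-yl]butanoic acid (both epimers at the phosphonate carbon)
Conditions: Pd(PPh3)4 (5 mol %), morpholine, THF, rt; dilute acid wash
Reagents that add atoms: none
Why: Tsuji–Trost deallylation ionises only the allyl ester and passes the allyl group to morpholine under conditions too mild to touch the lactone, the isolated alkenes or the base-sensitive C11' centre.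

Step 18
Reactants: 30 2-(diethoxyphosphoryl)-4-[(3S,3aR,5S,6S,7aR)-6-ethenyl-6-methyl-2-oxo-5-(prop-1-en-2-yl)octahydro-1-benzofuran-3-yl]butanoic acid; 23 (2R,4R,5R)-4-ethenyl-2-hydroxy-4-methyl-5-(prop-1-en-2-yl)cyclohexan-1-one
Product: 31 (1R,4R,5R)-5-ethenyl-5-methyl-2-oxo-4-(prop-1-en-2-yl)cyclohexyl 2-(diethoxyphosphoryl)-4-[(3S,3aR,5S,6S,7aR)-6-ethenyl-6-methyl-2-oxo-5-(prop-1-en-2-yl)octahydro-1-benzofuran-3-yl]butanoate (both epimers at the phosphonate carbon)
Conditions: DIC, DMAP (cat.), CH2Cl2, 0 °C → rt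
Reagents that add atoms: none
Why: Steglich esterification acylates the unhindered equatorial C8 hydroxyl group with retention, since the C8–O bond is not broken.

Step 19
Reactants: 31 (1R,4R,5R)-5-ethenyl-5-methyl-2-oxo-4-(prop-1-en-2-yl)cyclohexyl 2-(diethoxyphosphoryl)-4-[(3S,3aR,5S,6S,7aR)-6-ethenyl-6-methyl-2-oxo-5-(prop-1-en-2-yl)octahydro-1-benzofuran-3-yl]butanoate
Product: 32 target, (5R,6R,7aR)-6-ethenyl-3-{2-[(3S,3aR,5S,6S,7aR)-6-ethenyl-6-methyl-2-oxo-5-(prop-1-en-2-yl)octahydro-1-benzofuran-3-yl]ethyl}-6-methyl-5-(prop-1-en-2-yl)-5,6,7,7a-tetrahydro-1-benzofuran-2(4H)-one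
Conditions: LiCl, DBU, MeCN, 0 °C → rt
Reagents that add atoms: none
Why: Intramolecular Horner–Wadsworth–Emmons olefination under Masamune–Roush conditions closes the five-membered butenolide (C7=C11), removes the undefined phosphonate centre, uses a base too weak to epimerise C11', and leaves C8 in its preferred pseudo-equatorial C–O arrangement.

## Compound list

1 | methylglyoxal (2-oxopropanal) | CC(=O)C=O | starting material
2 | 2-(triphenyl-λ5-phosphanylidene)propanal | CC(C=O)=P(c1ccccc1)(c1ccccc1)c1ccccc1 | starting material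
3 | (E)-2-methyl-4-oxopent-2-enal | CC(=O)/C=C(\C)C=O | intermediate
4 | isoprene | C=CC(C)=C | starting material
5 | (2-methylidenebut-3-en-1-yl)potassium | [K+].[CH2-]C(=C)C=C | intermediate
6 | 3-methylidenepent-4-enoic acid | C=CC(=C)CC(=O)O | intermediate
7 | methyl 3-methylidenepent-4-enoate | C=CC(=C)CC(=O)OC | intermediate
8 | methyl 2-[(4R,5R)-5-acetyl-4-formyl-4-methylcyclohex-1-en-1-yl]acetate | COC(=O)CC1=CC[C@@](C)(C=O)[C@H](C(C)=O)C1 | intermediate
9 | methyl 2-[(4S,5S)-4-ethenyl-4-methyl-5-(prop-1-en-2-yl)cyclohex-1-en-1-yl]acetate | COC(=O)CC1=CC[C@@](C)(C=C)[C@H](C(C)=C)C1 | intermediate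
10 | methyl 2-[(1S,3S,4S,6S)-4-ethenyl-4-methyl-3-(prop-1-en-2-yl)-7-oxabicyclo[4.1.0]heptan-1-yl]acetate | COC(=O)C[C@]12O[C@H]1C[C@@](C)(C=C)[C@H](C(C)=C)C2 | intermediate
11 | methyl 2-[(1S,4S,5S)-4-ethenyl-4-methyl-2-oxo-5-(prop-1-en-2-yl)cyclohexyl]acetate | COC(=O)C[C@H]1C(=O)C[C@@](C)(C=C)[C@H](C(C)=C)C1 | intermediate
12 | methyl 2-[(1R,4S,5S)-4-ethenyl-4-methyl-2-oxo-5-(prop-1-en-2-yl)cyclohexyl]acetate | COC(=O)C[C@@H]1C(=O)C[C@@](C)(C=C)[C@H](C(C)=C)C1 | intermediate
13 | methyl 2-[(1R,2R,4S,5S)-4-ethenyl-2-hydroxy-4-methyl-5-(prop-1-en-2-yl)cyclohexyl]acetate (formed as its lithium alkoxide) | COC(=O)C[C@@H]1[C@H](O)C[C@@](C)(C=C)[C@H](C(C)=C)C1 | intermediate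
14 | (3aR,5S,6S,7aR)-6-ethenyl-6-methyl-5-(prop-1-en-2-yl)hexahydro-1-benzofuran-2(3H)-one | C1C(=O)O[C@@H]2C[C@@](C)(C=C)[C@H](C(=C)C)C[C@H]12 | intermediate
15 | (3S,3aR,5S,6S,7aR)-3-[(dimethylamino)methyl]-6-ethenyl-6-methyl-5-(prop-1-en-2-yl)hexahydro-1-benzofuran-2(3H)-one | CN(C)C[C@H]1C(=O)O[C@@H]2C[C@@](C)(C=C)[C@H](C(=C)C)C[C@H]12 | intermediate
16 | {[(3S,3aR,5S,6S,7aR)-6-ethenyl-6-methyl-2-oxo-5-(prop-1-en-2-yl)octahydro-1-benzofuran-3-yl]methyl}trimethylammonium iodide | C[N+](C)(C)C[C@H]1C(=O)O[C@@H]2C[C@@](C)(C=C)[C@H](C(=C)C)C[C@H]12.[I-] | intermediate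
17 | (3aR,5S,6S,7aR)-6-ethenyl-6-methyl-3-methylidene-5-(prop-1-en-2-yl)hexahydro-1-benzofuran-2(3H)-one | C=C1C(=O)O[C@@H]2C[C@@](C)(C=C)[C@H](C(=C)C)C[C@H]12 | intermediate
18 | methyl vinyl ketone | C=CC(C)=O | starting material
19 | (buta-1,3-dien-2-yloxy)tri(propan-2-yl)silane | C=CC(=C)O[Si](C(C)C)(C(C)C)C(C)C | intermediate
20 | (1S,6S)-6-acetyl-1-methyl-4-[(triisopropylsilyl)oxy]cyclohex-3-ene-1-carbaldehyde | CC(C)[Si](OC1=CC[C@](C)(C=O)[C@@H](C(C)=O)C1)(C(C)C)C(C)C | intermediate
21 | {[(4R,5R)-4-ethenyl-4-methyl-5-(prop-1-en-2-yl)cyclohex-1-en-1-yl]oxy}tri(propan-2-yl)silane | CC(C)[Si](OC1=CC[C@](C)(C=C)[C@@H](C(C)=C)C1)(C(C)C)C(C)C | intermediate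
22 | (2R,4R,5R)-4-ethenyl-4-methyl-5-(prop-1-en-2-yl)-2-[(triisopropylsilyl)oxy]cyclohexan-1-one | O=C1[C@H](O[Si](C(C)C)(C(C)C)C(C)C)C[C@](C)(C=C)[C@@H](C(C)=C)C1 | intermediate
23 | (2R,4R,5R)-4-ethenyl-2-hydroxy-4-methyl-5-(prop-1-en-2-yl)cyclohexan-1-one | O=C1[C@H](O)C[C@](C)(C=C)[C@@H](C(C)=C)C1 | intermediate
24 | allyl 2-(diethoxyphosphoryl)acetate | C=CCOC(=O)CP(=O)(OCC)OCC | starting material
25 | tert-butyl bromoacetate | CC(C)(C)OC(=O)CBr | starting material
26 | 4-tert-butyl 1-(prop-2-en-1-yl) 2-(diethoxyphosphoryl)butanedioate (racemic) | C=CCOC(=O)C(CC(=O)OC(C)(C)C)P(=O)(OCC)OCC | intermediate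
27 | 3-(diethoxyphosphoryl)-4-oxo-4-(prop-2-en-1-yloxy)butanoic acid (racemic) | C=CCOC(=O)C(CC(=O)O)P(=O)(OCC)OCC | intermediate
28 | 4-(1,3-dioxoisoindolin-2-yl) 1-(prop-2-en-1-yl) 2-(diethoxyphosphoryl)butanedioate (racemic) | C=CCOC(=O)C(CC(=O)ON1C(=O)c2ccccc2C1=O)P(=O)(OCC)OCC | intermediate
29 | prop-2-en-1-yl 2-(diethoxyphosphoryl)-4-[(3S,3aR,5S,6S,7aR)-6-ethenyl-6-methyl-2-oxo-5-(prop-1-en-2-yl)octahydro-1-benzofuran-3-yl]butanoate (both epimers at the phosphonate carbon) | C=CCOC(=O)C(CC[C@@H]1C(=O)O[C@@H]2C[C@@](C)(C=C)[C@H](C(=C)C)C[C@H]12)P(=O)(OCC)OCC | intermediate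
30 | 2-(diethoxyphosphoryl)-4-[(3S,3aR,5S,6S,7aR)-6-ethenyl-6-methyl-2-oxo-5-(prop-1-en-2-yl)octahydro-1-benzofuran-3-yl]butanoic acid (both epimers at the phosphonate carbon) | OC(=O)C(CC[C@@H]1C(=O)O[C@@H]2C[C@@](C)(C=C)[C@H](C(=C)C)C[C@H]12)P(=O)(OCC)OCC | intermediate
31 | (1R,4R,5R)-5-ethenyl-5-methyl-2-oxo-4-(prop-1-en-2-yl)cyclohexyl ester of 30 (both epimers at the phosphonate carbon) | O=C1[C@H](OC(=O)C(CC[C@@H]2C(=O)O[C@@H]3C[C@@](C)(C=C)[C@H](C(=C)C)C[C@H]23)P(=O)(OCC)OCC)C[C@](C)(C=C)[C@@H](C(C)=C)C1 | intermediate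
32 | (5R,6R,7aR)-6-ethenyl-3-{2-[(3S,3aR,5S,6S,7aR)-6-ethenyl-6-methyl-2-oxo-5-(prop-1-en-2-yl)octahydro-1-benzofuran-3-yl]ethyl}-6-methyl-5-(prop-1-en-2-yl)-5,6,7,7a-tetrahydro-1-benzofuran-2(4H)-one | C=C[C@@]1(C)C[C@H]2OC(=O)C(CC[C@@H]3C(=O)O[C@@H]4C[C@@](C)(C=C)[C@H](C(=C)C)C[C@H]34)=C2C[C@@H]1C(=C)C | target

## Step count and risks

Total step count: 19. Longest linear sequence: 12 steps (steps 2–9 and 16–19).

**Step 4.** What may go wrong:
- Orientation control may be lost (acetyl-directed instead of formyl-directed approach).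
- Turnover may be slow, because diene 7 is only weakly polarised by its CH2CO2Me branch.
- Facial control may erode if the catalyst also binds the acetyl oxygen.

The fallback sets out from 19 and 3 and comes back at 9. The cycloaddition is run on the strongly polarised silyloxydiene 19 with 3 and the catalyst enantiomer of step 4. This should give the enantiomer of 20, (1R,6R)-6-acetyl-1-methyl-4-[(triisopropylsilyl)oxy]cyclohex-3-ene-1-carbaldehyde F1. Takai–Lombardo methylenation as in step 12 gives {[(4S,5S)-4-ethenyl-4-methyl-5-(prop-1-en-2-yl)cyclohex-1-en-1-yl]oxy}tri(propan-2-yl)silane F2. CsF and PhNTf2 in DME turn it, with the double bond held in place, into (4S,5S)-4-ethenyl-4-methyl-5-(prop-1-en-2-yl)cyclohex-1-en-1-yl trifluoromethanesulfonate F3. Negishi-type coupling of F3 under Pd(PPh3)4 in THF with bromo(2-methoxy-2-oxoethyl)zinc F4, made from methyl bromoacetate and Zn, installs the C7' branch and delivers 9.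

**Step 7.** What may go wrong: the C7' cation may be diverted into ring contraction, or be captured by the ester carbonyl or the isopropenyl group, instead of undergoing the hydride shift.

The fallback sets out from 10 and comes back at 14. Camphorsulfonic acid in wet CH2Cl2 lets the ester carbonyl open the epoxide at C8' in the 5-exo mode with inversion. This gives (3aS,5S,6S,7aR)-6-ethenyl-3a-hydroxy-6-methyl-5-(prop-1-en-2-yl)hexahydro-1-benzofuran-2(3H)-one F5, whose O8' is already cis to the C10' methyl group. Dehydration with methyl N-(triethylammoniosulfonyl)carbamate gives (5S,6S,7aR)-6-ethenyl-6-methyl-5-(prop-1-en-2-yl)-5,6,7,7a-tetrahydro-1-benzofuran-2(4H)-one F6. Conjugate reduction with [(Ph3P)CuH]6 (cat.) and polymethylhydrosiloxane in toluene/t-BuOH delivers hydride to C7' on the face of H8', leaves the isolated alkenes alone, and gives 14.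

**Step 16.** What may go wrong:
- The acceptor may capture the radical too slowly.
- The radical may be reduced prematurely.
- The final hydrogen transfer at C11' may have too little facial bias.

The fallback sets out from 17 and 24 and comes back at 29. It reverses the roles of the partners and sets C11' in an ionic step. Copper-catalysed conjugate borylation of 17 (CuCl, NaOt-Bu, bis[2-(diphenylphosphino)phenyl] ether, B2pin2, MeOH, THF) with protonation of the enolate on the convex face gives (3S,3aR,5S,6S,7aR)-6-ethenyl-6-methyl-5-(prop-1-en-2-yl)-3-[(4,4,5,5-tetramethyl-1,3,2-dioxaborolan-2-yl)methyl]hexahydro-1-benzofuran-2(3H)-one F7. NaBO3·4H2O in THF/H2O gives (3R,3aR,5S,6S,7aR)-6-ethenyl-3-(hydroxymethyl)-6-methyl-5-(prop-1-en-2-yl)hexahydro-1-benzofuran-2(3H)-one F8. I2, PPh3 and imidazole give (3S,3aR,5S,6S,7aR)-6-ethenyl-3-(iodomethyl)-6-methyl-5-(prop-1-en-2-yl)hexahydro-1-benzofuran-2(3H)-one F9. Separately, 24 is condensed with paraformaldehyde (piperidine, MeOH; then TsOH, toluene) to prop-2-en-1-yl 2-(diethoxyphosphoryl)prop-2-enoate F10. Tin-free Giese addition of the C13' radical from F9 to the doubly activated alkene F10 ((Me3Si)3SiH, AIBN, toluene, 80 °C) gives 29.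

## Further compounds

F1 | step 4 | (1R,6R)-6-acetyl-1-methyl-4-[(triisopropylsilyl)oxy]cyclohex-3-ene-1-carbaldehyde | CC(C)[Si](OC1=CC[C@@](C)(C=O)[C@H](C(C)=O)C1)(C(C)C)C(C)C
F2 | step 4 | {[(4S,5S)-4-ethenyl-4-methyl-5-(prop-1-en-2-yl)cyclohex-1-en-1-yl]oxy}tri(propan-2-yl)silane | CC(C)[Si](OC1=CC[C@@](C)(C=C)[C@H](C(C)=C)C1)(C(C)C)C(C)C
F3 | step 4 | (4S,5S)-4-ethenyl-4-methyl-5-(prop-1-en-2-yl)cyclohex-1-en-1-yl trifluoromethanesulfonate | O=S(=O)(OC1=CC[C@@](C)(C=C)[C@H](C(C)=C)C1)C(F)(F)F
F4 | step 4 | bromo(2-methoxy-2-oxoethyl)zinc | COC(=O)C[Zn]Br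
F5 | step 7 | (3aS,5S,6S,7aR)-6-ethenyl-3a-hydroxy-6-methyl-5-(prop-1-en-2-yl)hexahydro-1-benzofuran-2(3H)-one | C1C(=O)O[C@@H]2C[C@@](C)(C=C)[C@H](C(=C)C)C[C@]12O
F6 | step 7 | (5S,6S,7aR)-6-ethenyl-6-methyl-5-(prop-1-en-2-yl)-5,6,7,7a-tetrahydro-1-benzofuran-2(4H)-one | O=C1O[C@@H]2C[C@@](C)(C=C)[C@H](C(=C)C)CC2=C1
F7 | step 16 | (3S,3aR,5S,6S,7aR)-6-ethenyl-6-methyl-5-(prop-1-en-2-yl)-3-[(4,4,5,5-tetramethyl-1,3,2-dioxaborolan-2-yl)methyl]hexahydro-1-benzofuran-2(3H)-one | CC1(C)OB(C[C@@H]2C(=O)O[C@@H]3C[C@@](C)(C=C)[C@H](C(=C)C)C[C@H]23)OC1(C)C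
F8 | step 16 | (3R,3aR,5S,6S,7aR)-6-ethenyl-3-(hydroxymethyl)-6-methyl-5-(prop-1-en-2-yl)hexahydro-1-benzofuran-2(3H)-one | OC[C@@H]1C(=O)O[C@@H]2C[C@@](C)(C=C)[C@H](C(=C)C)C[C@H]12
F9 | step 16 | (3S,3aR,5S,6S,7aR)-6-ethenyl-3-(iodomethyl)-6-methyl-5-(prop-1-en-2-yl)hexahydro-1-benzofuran-2(3H)-one | IC[C@@H]1C(=O)O[C@@H]2C[C@@](C)(C=C)[C@H](C(=C)C)C[C@H]12
F10 | step 16 | prop-2-en-1-yl 2-(diethoxyphosphoryl)prop-2-enoate | C=CCOC(=O)C(=C)P(=O)(OCC)OCC
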